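## Analysis of the target

The target is a 1-aryltetralin (cyclolignan) diacetate. Ring A is a benzene ring with OMe on C6 and a free OH on C7. Ring B is the carbocycle C1–C2–C3–C4–C4a–C8a fused to it. A 4-hydroxy-3,5-dimethoxyphenyl ring (ring C) sits on C1, C2 and C3 each carry a CH2OAc arm, and C4 is a methylene.

The three stereocentres are contiguous, (1S,2R,3R), and all-trans. The aryl group on C1 and the arm on C3 lie on one face and the arm on C2 on the other, so all three substituents can be pseudo-equatorial on the half-chair of ring B. This is the most stable arrangement.

C2 and C3 become epimerisable once their arms are at the ester oxidation level. C1 is a diarylmethine with no such handle and must be set by absolute stereocontrol. It is the hard centre, because its two aryl groups are both electron-rich and differ only in substitution pattern.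

The sensitive groups are the two free phenols and the two primary acetates. The phenol of ring C is para to the C1–H bond and invites oxidation to a quinone methide. The acetates do not survive base or hydride. The phenols are therefore unmasked last under neutral conditions, and the acetates are put on while the phenols are still protected.

The plan rests on the C2–C3 bond. It is the bond of ring B opposite the aromatic C4a–C8a bond, and both of its carbons bear a one-carbon oxygenated arm. Both can therefore be ester α-carbons of an open-chain diester whose only stereocentre is C1.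

## Retrosynthetic reasoning

**End game.** The phenols of 19 are traced back to the benzyl ethers of 18, which leave by hydrogenolysis without touching acetates or the C1–H bond. The acetates of 18 come from diol 17; acylation needs no selectivity because both phenols are still benzylated. Diol 17 comes from diester 16 by hydride reduction. No skeletal bond is cut here; the purpose is to bring C2 and C3 to the ester level, where both are acidic.

**C2–C3 (key disconnection).** In 16 the C2–C3 bond is cut. It is the only ring-B bond whose two ends are both α to a carbonyl group. The cut gives the open-chain diester 14, in which C2 and C3 are the methylene groups of two ester arms and only C1 is stereogenic. Cutting C1–C8a or C1–C2 instead would leave two or three contiguous centres on an open chain with nothing to relay them. In the forward direction the bis-enolate 15 must be oxidised so that its two α-carbons join within the molecule, and C1 must steer C2 and C3 into the all-trans arrangement. That arrangement is also the thermodynamic one and both new centres stay enolisable in 16, so a kinetic shortfall can be repaired by equilibration.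

**C1–ring C.** The diarylmethine of 14 is cut at the bond from C1 to ring C, giving enoate 8 and boronic acid 13. This bond is chosen over C1–C8a because ring C is symmetric and has no ortho substituent, so its boron derivative should transfer readily. Ring A, with its ortho propanoate chain, is better placed on the acceptor. The forward reaction, a catalytic enantioselective conjugate arylation, must deliver the aryl group to the Re face of the β-carbon of 8. It is the only step that uses an external source of chirality.

**Ring A fragment.** Enoate 8 is cut at the bond from ring A to the alkene carbon (the later C8a–C1 bond), giving aryl bromide 6 and methyl acrylate 7 through a Heck-type vinylation. The saturated arm of 6 is traced through alkene 5 to aldehyde 2 and phosphonate 3 (olefination through carbanion 4, then saturation of the C3=C4 double bond). Aldehyde 2 is the bromination product of 1. The bromine enters para to the methoxy group, which is the carbon that becomes C8a, so the substitution pattern of ring A is fixed by 1.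

**Ring C fragment.** Boronic acid 13 comes from aryl bromide 10 by halogen–metal exchange and borylation (through 11 and 12), and 10 is the benzyl ether of phenol 9. Benzyl is used on both phenols because it survives strong base, hydride and a one-electron oxidant and leaves in one neutral step.

## Alternatives that were turned down

**Alternative 1:** The two exocyclic carbons are removed together. The C2–CH2 and C3–CH2 bonds are traced to a [2+2] cycloaddition of dichloroketene A3, generated in the flask, to the C2=C3 double bond of the 1-aryl-1,4-dihydronaphthalene A2. This should give the cis-fused dichlorocyclobutanone A1 on the face away from the C1 aryl group.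
- For: two C–C bonds form in one step, the cycloaddition is dependable on cis-disubstituted cycloalkenes and tolerates electron-rich arenes, and face selection by the neighbouring centre is probably more clear-cut than in a radical ring closure.
- Against: the ring fusion of A1 is necessarily cis, so C3 has to be inverted later. The four-membered ring must then be cut between its CCl2 and C=O carbons (dechlorination, regioselective oxidative scission beside electron-rich arenes, reduction), which puts five or more steps after the key step. A2 is a skipped diene whose C1–H bond is doubly benzylic and allylic, so isomerisation into conjugation or aromatisation would erase its only stereocentre, and no direct catalytic entry to enantiopure A2 is evident.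
- Comparison: the chosen plan forms only one bond in its key step, but it delivers both arms at the ester level, trans by preference, from a configurationally robust precursor, with three routine steps left.

**Alternative 2:** Both bonds to C2 are cut (C1–C2 and C2–C3), so C2 becomes the central carbon of dimethyl malonate A6. The substrate is the para-quinone methide A5, which carries an allylic carbonate on the ortho chain of ring A. An enantioselective 1,6-addition of A6 under a chiral hydrogen-bonding catalyst would set C1. A palladium-catalysed allylic alkylation in the same flask would then close ring B at the inner allyl terminus (six- over eight-membered ring) to give the vinyl diester A4.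
- For: two skeletal bonds and the ring form in one operation from a very cheap building block, and the ring C phenol emerges free. In bonds per step this plan is the stronger one.
- Against: a quinone methide from a 2,6-dimethoxyphenol lacks the bulky flanking groups that make the usual substrates stable and selective, and its methide carbon bears an ortho-substituted aryl group. C2 arrives as a quaternary gem-diester, so one ester must be removed (Krapcho reaction) and C2 becomes stereogenic only afterwards. The vinyl group on C3 has one carbon too many and must be cleaved oxidatively beside a free electron-rich phenol. The C3 configuration depends on a 1,3-relay across the quaternary carbon. About six steps follow the key step.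
- Comparison: the chosen plan brings C2 and C3 in at the correct substitution and oxidation level, and its enantioselective step belongs to a well-established reaction class.

**Alternative 3:** Ring A itself is dismantled. The bonds C4a–C8a and C7–C8 are cut, leading to A8, an open chain that already carries C1–C3, with a terminal alkyne on C1 and a 3-bromo-4-methoxy-2-pyrone on C4. Heating would cause an intramolecular Diels–Alder addition of the alkyne across the pyrone and a decarboxylative cycloreversion, giving bromoarene A7 with rings A and B formed together.
- For: no reagent is needed, two rings form in one step, and the substitution pattern of ring A is fixed beyond doubt. In complexity gained per step it is the strongest of the four plans.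
- Against: ring A is a plain guaiacyl ring that can be bought. All three contiguous stereocentres would have to be set on an open chain, and C1, being propargylic and benzylic, may racemise through the allene at the temperature required. The bromine on C7 must still be turned into a hydroxyl group beside two acetates (borylation and oxidation, two more steps), and the pyrone adds several steps.
- Comparison: the chosen plan takes ring A as purchased, needs one stereocentre from outside and lets the ring closure set the other two.

Key step: step 8

Remark: 4-(benzyloxy)-3-methoxybenzaldehyde (1, O-benzylvanillin) is taken as a catalogue compound, one benzylation away from vanillin.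
Remark: in step 7 the diene ligand L* is the enantiomer of 2,5-diphenylbicyclo[2.2.2]octa-2,5-diene that delivers the aryl group to the Re face of the β-carbon of 8; which enantiomer this is must be fixed by a configurational check on 14, and both are accessible.

Step 1
Reactants: 1 4-(benzyloxy)-3-methoxybenzaldehyde
Product: 2 4-(benzyloxy)-2-bromo-5-methoxybenzaldehyde
Conditions: Br2 (1.05 equiv), NaOAc, AcOH, rt
Reagents that add atoms: bromine, BrBr
Why: Electrophilic aromatic bromination; with the phenol etherified, the free position para to the methoxy group is the most activated site, the usual outcome for O-alkylvanillins, and NaOAc buffers the HBr so the benzyl ether is not cleaved.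

Step 2
Reactants: 2 4-(benzyloxy)-2-bromo-5-methoxybenzaldehyde; 3 trimethyl phosphonoacetate
Product: 5 methyl (E)-3-[4-(benzyloxy)-2-bromo-5-methoxyphenyl]prop-2-enoate, via sodium phosphonoacetate carbanion 4 (not isolated)
Conditions: NaH, THF, 0 °C; then 2, 0 °C → rt
Reagents that add atoms: none
Why: Horner–Wadsworth–Emmons olefination of an aromatic aldehyde with a stabilised phosphonate anion, reliably E-selective; the geometry is of no consequence because the alkene is saturated next.

Step 3
Reactants: 5 methyl (E)-3-[4-(benzyloxy)-2-bromo-5-methoxyphenyl]prop-2-enoate
Product: 6 methyl 3-[4-(benzyloxy)-2-bromo-5-methoxyphenyl]propanoate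
Conditions: H2 (4 atm), RhCl(PPh3)3 (5 mol%), toluene/MeOH, 50 °C
Reagents that add atoms: none
Why: Homogeneous hydrogenation with RhCl(PPh3)3 saturates a disubstituted cinnamate alkene but does not hydrogenolyse benzyl ethers or aryl C–Br bonds, which is why it is preferred to Pd/C here.

Step 4
Reactants: 6 methyl 3-[4-(benzyloxy)-2-bromo-5-methoxyphenyl]propanoate; 7 methyl acrylate
Product: 8 methyl (E)-3-[5-(benzyloxy)-4-methoxy-2-(3-methoxy-3-oxopropyl)phenyl]prop-2-enoate
Conditions: Pd(OAc)2 (5 mol%), P(o-tol)3 (12 mol%), Et3N, DMF, 100 °C
Reagents that add atoms: none
Why: Mizoroki–Heck reaction of an aryl bromide with an acrylate; syn carbopalladation and syn β-hydride elimination give the E-enoate, and the bulky P(o-tol)3 is the standard ligand for electron-rich, ortho-substituted aryl bromides.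

Step 5
Reactants: 9 4-bromo-2,6-dimethoxyphenol
Product: 10 2-(benzyloxy)-5-bromo-1,3-dimethoxybenzene
Conditions: BnBr, K2CO3, DMF, 60 °C
Reagents that add atoms: benzyl bromide, BrCc1ccccc1
Why: Williamson ether synthesis; the phenoxide is flanked by two methoxy groups but is alkylated readily by a benzylic halide in a dipolar aprotic solvent.

Step 6
Reactants: 10 2-(benzyloxy)-5-bromo-1,3-dimethoxybenzene
Product: 13 [4-(benzyloxy)-3,5-dimethoxyphenyl]boronic acid, via aryllithium 11 (not isolated), via lithium aryltriisopropoxyborate 12 (not isolated)
Conditions: n-BuLi, THF, −78 °C; B(OiPr)3, −78 °C → rt; 1 M HCl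
Reagents that add atoms: triisopropyl borate, CC(C)OB(OC(C)C)OC(C)C; water, O
Why: Bromine–lithium exchange at −78 °C outruns any deprotonation, the aryllithium is trapped by the borate as an ate complex, and acidic hydrolysis releases the boronic acid.

Step 7
Reactants: 8 methyl (E)-3-[5-(benzyloxy)-4-methoxy-2-(3-methoxy-3-oxopropyl)phenyl]prop-2-enoate; 13 [4-(benzyloxy)-3,5-dimethoxyphenyl]boronic acid
Product: 14 methyl (3S)-3-[4-(benzyloxy)-3,5-dimethoxyphenyl]-3-[5-(benzyloxy)-4-methoxy-2-(3-methoxy-3-oxopropyl)phenyl]propanoate
Conditions: [RhCl(C2H4)2]2 (2.5 mol%), chiral diene L* (5.5 mol%), KOH (0.2 equiv), dioxane/H2O 10:1, 50 °C; 13 (2 equiv)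
Reagents that add atoms: none
Why: Rhodium-catalysed asymmetric conjugate addition of an arylboronic acid to a β-aryl enoate (Hayashi–Miyaura reaction): transmetallation gives an aryl–rhodium species on the C2-symmetric diene, the enoate binds through one enantioface, and aryl migration to the Re face of the β-carbon should create C1 as (S). The resulting rhodium enolate is protonated by water, and the saturated ester arm is a spectator.

Step 8
Reactants: 14 methyl (3S)-3-[4-(benzyloxy)-3,5-dimethoxyphenyl]-3-[5-(benzyloxy)-4-methoxy-2-(3-methoxy-3-oxopropyl)phenyl]propanoate
Product: 16 dimethyl (1S,2R,3R)-7-(benzyloxy)-1-[4-(benzyloxy)-3,5-dimethoxyphenyl]-6-methoxy-1,2,3,4-tetrahydronaphthalene-2,3-dicarboxylate, via dilithium bis-enolate 15 (not isolated)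
Conditions: LiN(iPr)2 (2.3 equiv), THF, −78 °C, slow addition of 14; then CuCl2 (2.5 equiv) in DMF, −78 → 0 °C, 0.01 M; crude product: NaOMe (0.3 equiv), MeOH, 50 °C
Reagents that add atoms: none
Why: Two equivalents of LiN(iPr)2 turn both CH2CO2Me groups into lithium ester enolates (15); CuCl2 removes one electron from one enolate to give an α-ester radical, which adds to the carbon terminus of the second enolate, and a second equivalent of divalent copper oxidises the resulting radical anion, so the net change is loss of two electrons and formation of the C2–C3 σ bond. The closest known reaction type is the intramolecular oxidative coupling of diester dienolates with divalent copper halides or iodine to trans-cycloalkane-1,2-dicarboxylates, together with the copper-mediated dimerisation of ester enolates to succinates. Ring B closes in a 6-exo-trig mode: counted from the radical carbon, the attacked enolate carbon is the sixth atom and its enolate C=C bond lies outside the new ring, while the aromatic C4a–C8a bond holds the two termini cis and within bonding distance. C2 is controlled by C1: in the half-chair transition state the pendant aryl group should take the pseudo-equatorial position and the planar C2 terminus should turn its ester group to the opposite face, giving the 1,2-trans relationship. C3 is controlled by C2: the two ester groups avoid eclipsing and dipole repulsion and should end up trans, as in the simple cycloalkane cases. Cyclisation must beat intermolecular coupling and Claisen-type acylation; this is secured by high dilution, by adding 14 to excess base at −78 °C so that no enolate meets an un-enolised ester, and by the ortho-disubstituted arene that preorganises the chain. The all-trans arrangement is backed up thermodynamically: C2 and C3 are both α to esters and the all-trans isomer has all three substituents pseudo-equatorial, so the NaOMe treatment should convert any C2 or C3 epimer into 16, while C1, a diarylmethine without an activating carbonyl, is not touched.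

Step 9
Reactants: 16 dimethyl (1S,2R,3R)-7-(benzyloxy)-1-[4-(benzyloxy)-3,5-dimethoxyphenyl]-6-methoxy-1,2,3,4-tetrahydronaphthalene-2,3-dicarboxylate
Product: 17 [(1S,2R,3R)-7-(benzyloxy)-1-[4-(benzyloxy)-3,5-dimethoxyphenyl]-6-methoxy-1,2,3,4-tetrahydronaphthalene-2,3-diyl]dimethanol
Conditions: LiAlH4 (2.5 equiv), THF, 0 °C → rt; then H2O, aq NaOH
Reagents that add atoms: none
Why: Hydride reduction of both esters to primary alcohols; benzyl ethers are inert, and the centres at C2 and C3 already hold their thermodynamic configuration, so no erosion is expected.

Step 10
Reactants: 17 [(1S,2R,3R)-7-(benzyloxy)-1-[4-(benzyloxy)-3,5-dimethoxyphenyl]-6-methoxy-1,2,3,4-tetrahydronaphthalene-2,3-diyl]dimethanol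
Product: 18 [(1S,2R,3R)-7-(benzyloxy)-1-[4-(benzyloxy)-3,5-dimethoxyphenyl]-6-methoxy-1,2,3,4-tetrahydronaphthalene-2,3-diyl]bis(methylene) diacetate
Conditions: Ac2O, pyridine, DMAP (cat.), CH2Cl2, rt
Reagents that add atoms: acetic anhydride, CC(=O)OC(C)=O
Why: Nucleophile-catalysed acylation of two primary alcohols; no selectivity is needed because both phenols are still benzyl ethers.

Step 11
Reactants: 18 [(1S,2R,3R)-7-(benzyloxy)-1-[4-(benzyloxy)-3,5-dimethoxyphenyl]-6-methoxy-1,2,3,4-tetrahydronaphthalene-2,3-diyl]bis(methylene) diacetate
Product: 19 [(1S,2R,3R)-7-hydroxy-1-(4-hydroxy-3,5-dimethoxyphenyl)-6-methoxy-1,2,3,4-tetrahydronaphthalene-2,3-diyl]bis(methylene) diacetate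
Conditions: H2 (1 atm), 10% Pd/C, EtOAc, rt
Reagents that add atoms: none
Why: Hydrogenolysis of two aryl benzyl ethers under neutral conditions; the acetates, the methyl ethers and the C1–H bond (no benzylic C–O bond remains in the skeleton) are not affected.

## Compound list

1 | 4-(benzyloxy)-3-methoxybenzaldehyde | COc1cc(C=O)ccc1OCc1ccccc1 | starting material
2 | 4-(benzyloxy)-2-bromo-5-methoxybenzaldehyde | COc1cc(C=O)c(Br)cc1OCc1ccccc1 | intermediate
3 | trimethyl phosphonoacetate | COC(=O)CP(=O)(OC)OC | starting material
4 | sodium salt of the trimethyl phosphonoacetate carbanion | [Na+].COC(=O)[CH-]P(=O)(OC)OC | intermediate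
5 | methyl (E)-3-[4-(benzyloxy)-2-bromo-5-methoxyphenyl]prop-2-enoate | COC(=O)/C=C/c1cc(OC)c(OCc2ccccc2)cc1Br | intermediate
6 | methyl 3-[4-(benzyloxy)-2-bromo-5-methoxyphenyl]propanoate | COC(=O)CCc1cc(OC)c(OCc2ccccc2)cc1Br | intermediate
7 | methyl acrylate | C=CC(=O)OC | starting material
8 | methyl (E)-3-[5-(benzyloxy)-4-methoxy-2-(3-methoxy-3-oxopropyl)phenyl]prop-2-enoate | COC(=O)/C=C/c1cc(OCc2ccccc2)c(OC)cc1CCC(=O)OC | intermediate
9 | 4-bromo-2,6-dimethoxyphenol | COc1cc(Br)cc(OC)c1O | starting material
10 | 2-(benzyloxy)-5-bromo-1,3-dimethoxybenzene | COc1cc(Br)cc(OC)c1OCc1ccccc1 | intermediate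
11 | [4-(benzyloxy)-3,5-dimethoxyphenyl]lithium | [Li]c1cc(OC)c(OCc2ccccc2)c(OC)c1 | intermediate
12 | lithium [4-(benzyloxy)-3,5-dimethoxyphenyl]tri(propan-2-yloxy)borate | [Li+].CC(C)O[B-](OC(C)C)(OC(C)C)c1cc(OC)c(OCc2ccccc2)c(OC)c1 | intermediate
13 | [4-(benzyloxy)-3,5-dimethoxyphenyl]boronic acid | COc1cc(B(O)O)cc(OC)c1OCc1ccccc1 | intermediate
14 | methyl (3S)-3-[4-(benzyloxy)-3,5-dimethoxyphenyl]-3-[5-(benzyloxy)-4-methoxy-2-(3-methoxy-3-oxopropyl)phenyl]propanoate | COC(=O)C[C@@H](c1cc(OC)c(OCc2ccccc2)c(OC)c1)c1cc(OCc2ccccc2)c(OC)cc1CCC(=O)OC | intermediate
15 | dilithium bis-enolate of 14 (enolate geometries not defined) | [Li+].[Li+].COC([O-])=C[C@@H](c1cc(OC)c(OCc2ccccc2)c(OC)c1)c1cc(OCc2ccccc2)c(OC)cc1CC=C([O-])OC | intermediate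
16 | dimethyl (1S,2R,3R)-7-(benzyloxy)-1-[4-(benzyloxy)-3,5-dimethoxyphenyl]-6-methoxy-1,2,3,4-tetrahydronaphthalene-2,3-dicarboxylate | COc1cc2c(cc1OCc3ccccc3)[C@H](c1cc(OC)c(OCc3ccccc3)c(OC)c1)[C@@H](C(=O)OC)[C@H](C(=O)OC)C2 | intermediate
17 | [(1S,2R,3R)-7-(benzyloxy)-1-[4-(benzyloxy)-3,5-dimethoxyphenyl]-6-methoxy-1,2,3,4-tetrahydronaphthalene-2,3-diyl]dimethanol | COc1cc2c(cc1OCc3ccccc3)[C@H](c1cc(OC)c(OCc3ccccc3)c(OC)c1)[C@@H](CO)[C@H](CO)C2 | intermediate
18 | [(1S,2R,3R)-7-(benzyloxy)-1-[4-(benzyloxy)-3,5-dimethoxyphenyl]-6-methoxy-1,2,3,4-tetrahydronaphthalene-2,3-diyl]bis(methylene) diacetate | COc1cc2c(cc1OCc3ccccc3)[C@H](c1cc(OC)c(OCc3ccccc3)c(OC)c1)[C@@H](COC(C)=O)[C@H](COC(C)=O)C2 | intermediate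
19 | [(1S,2R,3R)-7-hydroxy-1-(4-hydroxy-3,5-dimethoxyphenyl)-6-methoxy-1,2,3,4-tetrahydronaphthalene-2,3-diyl]bis(methylene) diacetate | COc1cc2c(cc1O)[C@H](c1cc(OC)c(O)c(OC)c1)[C@@H](COC(C)=O)[C@H](COC(C)=O)C2 | target

## Step count and risk

Total: 11 steps. Longest linear sequence: 9 steps (steps 1, 2, 3, 4, 7, 8, 9, 10, 11, from compound 1); steps 5 and 6 form the side branch to 13.

**Step 8 (key step).** The most likely failure is that ring closure loses to intermolecular coupling and oligomerisation, to over-oxidation of the α-ester radical (α-chlorination or dehydrogenation to an unsaturated ester), or to Claisen-type acylation giving a seven-membered β-keto ester if an enolate sits beside an un-enolised ester. Incomplete diastereoselection is less serious because the NaOMe stage corrects it. Fallback, setting out from 14: the bis-enolate 15 would be silylated (LiN(iPr)2, then Me3SiCl, THF, −78 °C) and the bis(trimethylsilyl ketene acetal) F1 freed from salts under anhydrous conditions. Treatment with TiCl4 in CH2Cl2 at −78 °C, the known oxidative coupling of ketene silyl acetals to succinates by tetravalent titanium, would join the two α-carbons with no free enolate present. The same NaOMe equilibration would bring the route back at 16.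

**Step 7.** Carbometallation of the electron-rich, ortho-substituted cinnamate may be slow, so that protodeboronation of the electron-rich boronic acid consumes the aryl donor; the catalyst may also discriminate the two alkene faces poorly. Fallback, setting out from 6, with auxiliary control in place of catalyst control:
- Heck coupling with acrylic acid (Pd(OAc)2, P(o-tol)3, Et3N) would give (E)-3-[5-(benzyloxy)-4-methoxy-2-(3-methoxy-3-oxopropyl)phenyl]prop-2-enoic acid F2.
- Activation with pivaloyl chloride and Et3N would give the mixed pivalic anhydride F3, and acylation of (4R)-4-phenyl-1,3-oxazolidin-2-one (LiCl, Et3N) the N-enoyl oxazolidinone F4.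
- The arylmagnesium bromide F5, made from 10 and magnesium, would add with CuBr·SMe2 at −40 °C to the magnesium-chelated s-cis imide on the face away from the phenyl group. For the (4R) auxiliary this is the Re face of the β-carbon, giving the (3S) adduct F6.
- NaOMe in MeOH at 0 °C would release the auxiliary and return the route at 14.

**Step 3.** Hydrogenation of the conjugated, ortho-substituted alkene may be sluggish, and forcing it risks hydrodebromination. Fallback, setting out from 1, with the order of operations changed so that no C–Br bond is present during the reduction: Horner–Wadsworth–Emmons olefination of 1 with 3 would give methyl (E)-3-[4-(benzyloxy)-3-methoxyphenyl]prop-2-enoate F7. Conjugate reduction with NiCl2/NaBH4 in MeOH would give methyl 3-[4-(benzyloxy)-3-methoxyphenyl]propanoate F8. Bromination (Br2, NaOAc, AcOH), again para to the methoxy group, would return the route at 6.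

**Step 4.** Oxidative addition into the electron-rich, ortho-substituted C–Br bond may be slow, with catalyst decomposition and acrylate polymerisation at the temperature needed. Fallback, setting out from 6: Suzuki–Miyaura coupling with commercial methyl (E)-3-(4,4,5,5-tetramethyl-1,3,2-dioxaborolan-2-yl)acrylate (Pd(OAc)2, SPhos, K3PO4, toluene/H2O, 80 °C). The alkene then arrives by transmetallation instead of carbopalladation, and the route returns directly at 8; no new compound arises (F0).

## Further compounds

F1 | step 8 | bis(trimethylsilyl ketene acetal) of 14 | COC(O[Si](C)(C)C)=C[C@@H](c1cc(OC)c(OCc2ccccc2)c(OC)c1)c1cc(OCc2ccccc2)c(OC)cc1CC=C(OC)O[Si](C)(C)C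
F2 | step 7 | (E)-3-[5-(benzyloxy)-4-methoxy-2-(3-methoxy-3-oxopropyl)phenyl]prop-2-enoic acid | COC(=O)CCc1cc(OC)c(OCc2ccccc2)cc1/C=C/C(=O)O
F3 | step 7 | mixed anhydride of F2 with pivalic acid | COC(=O)CCc1cc(OC)c(OCc2ccccc2)cc1/C=C/C(=O)OC(=O)C(C)(C)C
F4 | step 7 | (4R)-3-[(E)-3-[5-(benzyloxy)-4-methoxy-2-(3-methoxy-3-oxopropyl)phenyl]prop-2-enoyl]-4-phenyl-1,3-oxazolidin-2-one | COC(=O)CCc1cc(OC)c(OCc2ccccc2)cc1/C=C/C(=O)N1[C@H](c2ccccc2)COC1=O
F5 | step 7 | [4-(benzyloxy)-3,5-dimethoxyphenyl]magnesium bromide | Br[Mg]c1cc(OC)c(OCc2ccccc2)c(OC)c1
F6 | step 7 | (4R)-3-[(3S)-3-[4-(benzyloxy)-3,5-dimethoxyphenyl]-3-[5-(benzyloxy)-4-methoxy-2-(3-methoxy-3-oxopropyl)phenyl]propanoyl]-4-phenyl-1,3-oxazolidin-2-one | O=C(C[C@@H](c1cc(OC)c(OCc2ccccc2)c(OC)c1)c1cc(OCc2ccccc2)c(OC)cc1CCC(=O)OC)N1[C@H](c2ccccc2)COC1=O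
F7 | step 3 | methyl (E)-3-[4-(benzyloxy)-3-methoxyphenyl]prop-2-enoate | COC(=O)/C=C/c1ccc(OCc2ccccc2)c(OC)c1
F8 | step 3 | methyl 3-[4-(benzyloxy)-3-methoxyphenyl]propanoate | COC(=O)CCc1ccc(OCc2ccccc2)c(OC)c1
F0 | step 4 | none | none
A1 | alternative 1 | cis-fused dichlorocyclobutanone on C2 and C3, anti to the C1 aryl group | COc1cc2c(cc1OCc3ccccc3)[C@H](c1cc(OC)c(OCc3ccccc3)c(OC)c1)[C@H]3C(Cl)(Cl)C(=O)[C@H]3C2
A2 | alternative 1 | (1S)-7-(benzyloxy)-1-[4-(benzyloxy)-3,5-dimethoxyphenyl]-6-methoxy-1,4-dihydronaphthalene | COc1cc2c(cc1OCc3ccccc3)[C@H](c1cc(OC)c(OCc3ccccc3)c(OC)c1)C=CC2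
A3 | alternative 1 | dichloroketene | ClC(Cl)=C=O
A4 | alternative 2 | dimethyl 7-(benzyloxy)-1-(4-hydroxy-3,5-dimethoxyphenyl)-6-methoxy-3-vinyl-3,4-dihydronaphthalene-2,2(1H)-dicarboxylate, C1 and C3 configured as in the target | COc1cc2c(cc1OCc3ccccc3)[C@H](c1cc(OC)c(O)c(OC)c1)C(C(=O)OC)(C(=O)OC)[C@H](C=C)C2
A5 | alternative 2 | para-quinone methide of ring C bearing ring A with an ortho (E)-4-(methoxycarbonyloxy)but-2-enyl chain | COC(=O)OC/C=C/Cc1cc(OC)c(OCc2ccccc2)cc1C=C1C=C(OC)C(=O)C(OC)=C1
A6 | alternative 2 | dimethyl malonate | COC(=O)CC(=O)OC
A7 | alternative 3 | [(1S,2R,3R)-1-[4-(benzyloxy)-3,5-dimethoxyphenyl]-7-bromo-6-methoxy-1,2,3,4-tetrahydronaphthalene-2,3-diyl]bis(methylene) diacetate | COc1cc2c(cc1Br)[C@H](c1cc(OC)c(OCc3ccccc3)c(OC)c1)[C@@H](COC(C)=O)[C@H](COC(C)=O)C2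
A8 | alternative 3 | 3-bromo-4-methoxy-2-pyrone carrying at C6 the open chain C4–C1 with both acetoxymethyl arms, the ring C aryl group and a terminal alkyne on C1, C1–C3 configured as in the target | COc1cc(C[C@@H](COC(C)=O)[C@H](COC(C)=O)[C@H](C#C)c2cc(OC)c(OCc3ccccc3)c(OC)c2)oc(=O)c1Br
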